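**Retrosynthetic overview**
1. The quinone comes from aerobic para-oxidation of a 2,6-disubstituted phenol in the last step. No ring is formed in the route; the only ring is bought as o-cresol.
2. The C7–C8 and C9–C10 bonds and both carbinol centres come from one three-component Pd-catalysed conjunctive coupling. A dienyl group shifts 1,2 from boron to a carbon of (Z)-1,2-diborylethene (acetylene + B2pin2), an alkenyl iodide caps the other carbon, and both C–B bonds are then oxidised to C–OH.
3. The left C9 dienyl iodide comes from methylalumination/iodination of 6-methylhept-5-en-1-yne, itself made from propyne dianion and prenyl bromide.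
4. The right C16 alkenyl iodide comes from hydrozirconation/iodination of a methyl alkyne. That alkyne comes from ortho-allylation of o-cresol with an allylic alcohol made by methylalumination/formaldehyde capture of hepta-1,5-diyne (silylpropyne + 1-bromobut-2-yne).

Assumption: side-chain carbons are numbered C1–C16 from the ring. The (SP,S'P) ligand antipode is taken to give the (8S,9S) series on this new substrate class; this must be checked experimentally, and both antipodes are sold.

**Step 1**
Reactants: 1 propyne; 2 prenyl bromide (1-bromo-3-methylbut-2-ene)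
Product: 5 6-methylhept-5-en-1-yne, via 1,3-dilithiopropyne 3 (not isolated), via lithium acetylide 4 (not isolated)
Conditions: 1, n-BuLi (2 equiv), TMEDA, Et2O/hexane, −78 → 0 °C; 2, −78 °C → rt; H2O
Reagents that add atoms: none
Why: In this dianion alkylation the more basic propargylic carbon of 3 attacks the primary allylic bromide by SN2, and the acetylide end stays untouched until the aqueous quench.

**Step 2**
Reactants: 5 6-methylhept-5-en-1-yne
Product: 7 (E)-1-iodo-2,6-dimethylhepta-1,5-diene, via alkenylalane 6 (not isolated)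
Conditions: Me3Al (2 equiv), Cp2ZrCl2 (0.25 equiv), CH2Cl2, 0 °C → rt; I2, THF, −30 → 0 °C
Reagents that add atoms: trimethylaluminium, C[Al](C)C; iodine, II
Why: Negishi zirconium-catalysed methylalumination adds Me and Al syn with Al on the terminal carbon, the trisubstituted alkene is inert, and iodinolysis of the C–Al bond keeps the E geometry.

**Step 3**
Reactants: 8 acetylene
Product: 9 (Z)-1,2-bis(4,4,5,5-tetramethyl-1,3,2-dioxaborolan-2-yl)ethene
Conditions: B2pin2, Pt(PPh3)4 (3 mol %), acetylene (1 atm), DMF, 80 °C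
Reagents that add atoms: bis(pinacolato)diboron, CC1(C)OB(B2OC(C)(C)C(C)(C)O2)OC1(C)C
Why: In this platinum-catalysed alkyne diboration the B–B bond adds oxidatively to zerovalent platinum, and syn insertion followed by reductive elimination can only give the cis-diborylalkene.

**Step 4**
Reactants: 10 1-(trimethylsilyl)propyne; 11 1-bromobut-2-yne
Product: 14 hepta-1,5-diyne, via 3-lithio-1-(trimethylsilyl)propyne 12 (not isolated), via silylated diyne 13 (not isolated)
Conditions: 10, n-BuLi, THF, −78 → −20 °C; 11, −78 °C → rt; then MeOH, K2CO3 (cat.), rt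
Reagents that add atoms: none
Why: The silyl-capped propargyllithium alkylates the primary propargylic bromide by SN2, the silyl cap blocks the acetylide and disfavours the allenyl pathway, and base-catalysed methanolysis then removes the alkynyl silane in the same flask.

**Step 5**
Reactants: 14 hepta-1,5-diyne
Product: 17 (E)-3-methyloct-2-en-6-yn-1-ol, via alkenylalane 15 (not isolated), via lithium alanate 16 (not isolated)
Conditions: Me3Al (1.5 equiv), Cp2ZrCl2 (0.25 equiv), CH2Cl2, 0 °C → rt; volatiles off; n-BuLi, hexane/THF, −78 → 0 °C; (CH2O)n, rt; H2O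
Reagents that add atoms: trimethylaluminium, C[Al](C)C; paraformaldehyde (as formaldehyde), C=O
Why: Negishi methylalumination is far faster on the terminal alkyne than on the methyl-capped internal one and is syn with Al on the terminal carbon, and the derived alanate adds to formaldehyde with retention to give the E allylic alcohol.

**Step 6**
Reactants: 17 (E)-3-methyloct-2-en-6-yn-1-ol; 18 o-cresol (2-methylphenol)
Product: 19 2-methyl-6-[(E)-3-methyloct-2-en-6-yn-1-yl]phenol
Conditions: 18 (3 equiv), acidic Al2O3, ClCH2CH2Cl, reflux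
Reagents that add atoms: none
Why: In this alumina-templated Friedel–Crafts ortho-allylation the surface binds the phenol oxygen and the allylic alcohol together, so the primary allyl terminus is delivered to the only free ortho carbon with the E alkene kept and the para position left open.

**Step 7**
Reactants: 19 2-methyl-6-[(E)-3-methyloct-2-en-6-yn-1-yl]phenol
Product: 23 tert-butyl{2-[(2E,6E)-7-iodo-3-methylocta-2,6-dien-1-yl]-6-methylphenoxy}dimethylsilane, via sodium phenoxide 20 (not isolated), via TBS ether 21 (not isolated), via alkenylzirconocene chloride 22 (not isolated)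
Conditions: NaH, TBSCl, THF, 0 °C → rt; Cp2Zr(H)Cl (2.2 equiv), 45 °C; I2, THF, −78 → 0 °C
Reagents that add atoms: tert-butyldimethylsilyl chloride, CC(C)(C)[Si](C)(C)Cl; iodine, II
Why: O-silylation leaves only inert NaCl, Schwartz hydrozirconation adds H–Zr syn, excess reagent equilibrates Zr to the less hindered methyl-bearing carbon (about 9:1, minor isomer removed by chromatography), and iodinolysis proceeds with retention to give the E iodide.

**Step 8**
Reactants: 7 (E)-1-iodo-2,6-dimethylhepta-1,5-diene; 9 (Z)-1,2-bis(pinacolatoboryl)ethene; 23 alkenyl iodide TBS ether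
Product: 28 (2E,6E,8S,9S,10E)-1-(2-hydroxy-3-methylphenyl)-3,7,11,15-tetramethylhexadeca-2,6,10,14-tetraene-8,9-diol, via dienyllithium 24 (not isolated), via boron ate complex 25 (not isolated), via syn-bis(boronic ester) 26 (not isolated), via TBS-protected diol 27 (not isolated)
Conditions: 7 (1.3 equiv), t-BuLi (2 equiv per 7), Et2O, −78 °C; 9 (1.3 equiv), THF, −78 °C → rt; 23 (1.0 equiv), Pd(OAc)2 (5 mol %), (SP,S'P)-1,1'-bis[bis(3,5-dimethylphenyl)phosphino]-2,2'-bis[(R)-α-(dimethylamino)benzyl]ferrocene (MandyPhos type, 6 mol %), KOTf (3 equiv), THF, 60 °C; then 3 M NaOH, 30% H2O2, THF/MeOH, 0 °C → rt; aq. NH4Cl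
Reagents that add atoms: hydrogen peroxide, OO
Why: Proposed new method: this is an enantioselective conjunctive cross-coupling on a β-boryl alkenylboron ate complex, in which 24 adds to one boron of symmetric 9 to give 25, the cationic alkenylpalladium species (divalent palladium, formed by oxidative addition of 23 to the zerovalent Pd–ligand complex and loss of iodide as KI) binds one face of the cis CH=CH unit rather than the more hindered trisubstituted dienyl C=C, the dienyl group then shifts 1,2 from four-coordinate boron to the adjacent carbon anti to Pd (helped by the empty p orbital of the second Bpin, which makes that carbon electrophilic and stabilises the new α-boryl C–Pd bond), and reductive elimination with retention completes a net anti dicarbofunctionalisation of a Z-alkene that can only give syn-26 with the ligand fixing the absolute sense, after which both C–B bonds are oxidised with retention to the (8S,9S)-diol and hydroxide/hydroperoxide strips the base-labile phenolic TBS group; the closest known reaction type is the Pd/MandyPhos conjunctive coupling of bis(alkenyl)borates and of β-alkyl- or β-silyl-substituted alkenylboron ate complexes.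

**Step 9**
Reactants: 28 phenol diol
Product: 29 2-[(2E,6E,8S,9S,10E)-8,9-dihydroxy-3,7,11,15-tetramethylhexadeca-2,6,10,14-tetraen-1-yl]-6-methylcyclohexa-2,5-diene-1,4-dione
Conditions: Co(salen) ([N,N'-bis(salicylidene)ethylenediaminato]cobalt, 15 mol %), O2 (1 atm), DMF, rt
Reagents that add atoms: dioxygen, O=O
Why: In this Co(salen)-catalysed aerobic phenol oxidation the cobalt–dioxygen adduct (from divalent cobalt) abstracts the phenolic hydrogen, O2 is taken up at the free para carbon of the 2,6-disubstituted phenoxyl radical, and the neutral conditions leave the alkenes, the diol and both stereocentres untouched.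

**Compound list**
1 | propyne | CC#C | starting material
2 | prenyl bromide (1-bromo-3-methylbut-2-ene) | CC(C)=CCBr | starting material
3 | 1,3-dilithiopropyne | [Li]CC#C[Li] | intermediate
4 | lithium 6-methylhept-5-en-1-yn-1-ide | [Li]C#CCCC=C(C)C | intermediate
5 | 6-methylhept-5-en-1-yne | C#CCCC=C(C)C | intermediate
6 | [(E)-2,6-dimethylhepta-1,5-dien-1-yl]dimethylalane | C[Al](C)/C=C(\C)CCC=C(C)C | intermediate
7 | (E)-1-iodo-2,6-dimethylhepta-1,5-diene | I/C=C(\C)CCC=C(C)C | intermediate
8 | acetylene | C#C | starting material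
9 | (Z)-1,2-bis(4,4,5,5-tetramethyl-1,3,2-dioxaborolan-2-yl)ethene | CC1(C)OB(/C=C\B2OC(C)(C)C(C)(C)O2)OC1(C)C | intermediate
10 | 1-(trimethylsilyl)propyne | CC#C[Si](C)(C)C | starting material
11 | 1-bromobut-2-yne | CC#CCBr | starting material
12 | 3-lithio-1-(trimethylsilyl)propyne | [Li]CC#C[Si](C)(C)C | intermediate
13 | hepta-1,5-diyn-1-yl(trimethyl)silane | CC#CCCC#C[Si](C)(C)C | intermediate
14 | hepta-1,5-diyne | C#CCCC#CC | intermediate
15 | dimethyl[(E)-2-methylhept-1-en-5-yn-1-yl]alane | C[Al](C)/C=C(\C)CCC#CC | intermediate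
16 | lithium butyl(dimethyl)[(E)-2-methylhept-1-en-5-yn-1-yl]alanate | [Li+].CCCC[Al-](C)(C)/C=C(\C)CCC#CC | intermediate
17 | (E)-3-methyloct-2-en-6-yn-1-ol | OC/C=C(\C)CCC#CC | intermediate
18 | o-cresol (2-methylphenol) | Cc1ccccc1O | starting material
19 | 2-methyl-6-[(E)-3-methyloct-2-en-6-yn-1-yl]phenol | CC#CCC/C(C)=C/Cc1cccc(C)c1O | intermediate
20 | sodium 2-methyl-6-[(E)-3-methyloct-2-en-6-yn-1-yl]phenolate | CC#CCC/C(C)=C/Cc1cccc(C)c1[O-].[Na+] | intermediate
21 | tert-butyl(dimethyl){2-methyl-6-[(E)-3-methyloct-2-en-6-yn-1-yl]phenoxy}silane | CC#CCC/C(C)=C/Cc1cccc(C)c1O[Si](C)(C)C(C)(C)C | intermediate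
22 | chlorobis(cyclopentadienyl)[(2E,6E)-alkenyl]zirconium, Zr on C7 (the methyl-bearing carbon) and trans to C5 | Cl[Zr](C1C=CC=C1)(C1C=CC=C1)/C(C)=C/CC/C(C)=C/Cc1cccc(C)c1O[Si](C)(C)C(C)(C)C | intermediate
23 | tert-butyl{2-[(2E,6E)-7-iodo-3-methylocta-2,6-dien-1-yl]-6-methylphenoxy}dimethylsilane | I/C(C)=C/CC/C(C)=C/Cc1cccc(C)c1O[Si](C)(C)C(C)(C)C | intermediate
24 | [(E)-2,6-dimethylhepta-1,5-dien-1-yl]lithium | [Li]/C=C(\C)CCC=C(C)C | intermediate
25 | lithium [(E)-2,6-dimethylhepta-1,5-dienyl][(Z)-2-(pinacolatoboryl)ethenyl](pinacolato)borate | [Li+].CC(C)=CCC/C(C)=C/[B-]1(/C=C\B2OC(C)(C)C(C)(C)O2)OC(C)(C)C(C)(C)O1 | intermediate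
26 | tert-butyl(dimethyl){2-methyl-6-[(2E,6E,8R,9R,10E)-3,7,11,15-tetramethyl-8,9-bis(pinacolatoboryl)hexadeca-2,6,10,14-tetraen-1-yl]phenoxy}silane (syn; same spatial arrangement as the 8S,9S diol) | CC(C)=CCC/C(C)=C/[C@H](B1OC(C)(C)C(C)(C)O1)[C@@H](B1OC(C)(C)C(C)(C)O1)/C(C)=C/CC/C(C)=C/Cc1cccc(C)c1O[Si](C)(C)C(C)(C)C | intermediate
27 | (2E,6E,8S,9S,10E)-1-{2-[(tert-butyldimethylsilyl)oxy]-3-methylphenyl}-3,7,11,15-tetramethylhexadeca-2,6,10,14-tetraene-8,9-diol | CC(C)=CCC/C(C)=C/[C@H](O)[C@@H](O)/C(C)=C/CC/C(C)=C/Cc1cccc(C)c1O[Si](C)(C)C(C)(C)C | intermediate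
28 | (2E,6E,8S,9S,10E)-1-(2-hydroxy-3-methylphenyl)-3,7,11,15-tetramethylhexadeca-2,6,10,14-tetraene-8,9-diol | CC(C)=CCC/C(C)=C/[C@H](O)[C@@H](O)/C(C)=C/CC/C(C)=C/Cc1cccc(C)c1O | intermediate
29 | 2-[(2E,6E,8S,9S,10E)-8,9-dihydroxy-3,7,11,15-tetramethylhexadeca-2,6,10,14-tetraen-1-yl]-6-methylcyclohexa-2,5-diene-1,4-dione | CC(C)=CCC/C(C)=C/[C@H](O)[C@@H](O)/C(C)=C/CC/C(C)=C/CC1=CC(=O)C=C(C)C1=O | target

**Total step count:** 9.
**Longest linear sequence:** 6 (steps 4, 5, 6, 7, 8, 9).

**Three steps most likely to fail**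

**Step 8 (the new step).**
- Risks: 25 may transfer an alkenyl group directly to palladium (Suzuki-type product), Pd may bind the wrong alkene, or face selectivity may be low on a cis-diboryl alkene.
- The fallback sets out from 7 and 23 and comes back to the route at 27. It uses the known Matteson asymmetric homologation, which keeps the boron-to-carbon 1,2-shift but runs it stoichiometrically under auxiliary control.
- Dienyllithium 24 (from 7, t-BuLi) is trapped with (4R,5R)-4,5-dicyclohexyl-2-isopropoxy-1,3,2-dioxaborolane to give the (R,R)-DICHED dienylboronic ester F1.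
- LiCHCl2 (CH2Cl2, n-BuLi, THF, −100 °C), then ZnCl2, gives the (S)-α-chloro allylic boronic ester F2.
- Lithium 4-methoxybenzyl oxide displaces chloride with inversion through a second 1,2-shift and gives the α-(4-methoxybenzyloxy) boronic ester F3.
- A second LiCHCl2/ZnCl2 homologation gives the α-chloro-β-alkoxy boronic ester F4.
- The alkenyllithium F5 (from 23, t-BuLi, −78 °C) displaces this chloride, again with inversion, and gives the secondary allylic boronic ester F6.
- NaBO3·4H2O oxidises the C–B bond with retention to the mono-PMB ether F7, and DDQ in CH2Cl2/pH 7 buffer frees 27.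
- A single director that gives (S)-chlorides in both homologations leads to the 8S,9S (syn) diol. The aryl silyl ether of 27 is then cleaved with NaOH in THF/MeOH, as at the end of step 8.

**Step 6.**
- Risks: para attack, acid-induced chroman formation from the ortho-allyl phenol, or low conversion on alumina.
- The fallback sets out from 17 and 18 and comes back at 19. It replaces the surface-templated Friedel–Crafts reaction by an SN2 C-alkylation of a phenoxide.
- PBr3 in Et2O at 0 °C converts 17 into (E)-1-bromo-3-methyloct-2-en-6-yne F8.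
- NaH and 18 in toluene give a suspension of sodium 2-methylphenolate F9. F8 alkylates its tight ion pair at the free ortho carbon at rt, and the minor O-allyl ether stays in the organic layer when 19 is extracted into strong aqueous-methanolic KOH.

**Step 7.**
- Risks: the roughly 9:1 regioisomeric iodides may be inseparable on a non-polar silyl ether, and three operations share one flask.
- The fallback sets out from 17 (with 18) and comes back at 23. The hydrometalation is moved to the small polar alcohol before the arene is attached, and the operations are run as separate steps.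
- 17 is treated with Cp2Zr(H)Cl (2.5 equiv, the first equivalent forming the zirconium alkoxide) at 45 °C and then with I2. This gives (2E,6E)-7-iodo-3-methylocta-2,6-dien-1-ol F10, whose regioisomer is removed by chromatography of the alcohols.
- F10 and 18 on acidic Al2O3 in refluxing ClCH2CH2Cl give 2-[(2E,6E)-7-iodo-3-methylocta-2,6-dien-1-yl]-6-methylphenol F11.
- TBSCl and imidazole in DMF convert F11 into 23.

**Further compounds**
F1 | step 8 | (4R,5R)-4,5-dicyclohexyl-2-[(E)-2,6-dimethylhepta-1,5-dien-1-yl]-1,3,2-dioxaborolane | CC(C)=CCC/C(C)=C/B1O[C@H](C2CCCCC2)[C@@H](C2CCCCC2)O1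
F2 | step 8 | (R,R)-DICHED [(S,E)-1-chloro-3,7-dimethylocta-2,6-dien-1-yl]boronate | CC(C)=CCC/C(C)=C/[C@@H](Cl)B1O[C@H](C2CCCCC2)[C@@H](C2CCCCC2)O1
F3 | step 8 | (R,R)-DICHED [(R,E)-1-(4-methoxybenzyloxy)-3,7-dimethylocta-2,6-dien-1-yl]boronate | CC(C)=CCC/C(C)=C/[C@H](OCc1ccc(OC)cc1)B1O[C@H](C2CCCCC2)[C@@H](C2CCCCC2)O1
F4 | step 8 | (R,R)-DICHED [(1S,2S,E)-1-chloro-2-(4-methoxybenzyloxy)-4,8-dimethylnona-3,7-dien-1-yl]boronate | CC(C)=CCC/C(C)=C/[C@H](OCc1ccc(OC)cc1)[C@@H](Cl)B1O[C@H](C2CCCCC2)[C@@H](C2CCCCC2)O1
F5 | step 8 | (2E,6Z)-alkenyllithium from 23 (Li in place of I) | [Li]/C(C)=C/CC/C(C)=C/Cc1cccc(C)c1O[Si](C)(C)C(C)(C)C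
F6 | step 8 | (R,R)-DICHED boronic ester carrying boron on C8 and the PMB ether on C9 of the full TBS-protected chain (syn, configuration as in the SMILES) | CC(C)=CCC/C(C)=C/[C@H](OCc1ccc(OC)cc1)[C@@H](B1O[C@H](C2CCCCC2)[C@@H](C2CCCCC2)O1)/C(C)=C/CC/C(C)=C/Cc1cccc(C)c1O[Si](C)(C)C(C)(C)C
F7 | step 8 | (8S,9S)-9-(4-methoxybenzyloxy)-8-ol of the TBS-protected chain | CC(C)=CCC/C(C)=C/[C@H](OCc1ccc(OC)cc1)[C@@H](O)/C(C)=C/CC/C(C)=C/Cc1cccc(C)c1O[Si](C)(C)C(C)(C)C
F8 | step 6 | (E)-1-bromo-3-methyloct-2-en-6-yne | BrC/C=C(\C)CCC#CC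
F9 | step 6 | sodium 2-methylphenolate | Cc1ccccc1[O-].[Na+]
F10 | step 7 | (2E,6E)-7-iodo-3-methylocta-2,6-dien-1-ol | I/C(C)=C/CC/C(C)=C/CO
F11 | step 7 | 2-[(2E,6E)-7-iodo-3-methylocta-2,6-dien-1-yl]-6-methylphenol | I/C(C)=C/CC/C(C)=C/Cc1cccc(C)c1O
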